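In this closed, stirred vessel of constant volume, starting material leaves by two ways, and you want to know which form holds most of it at the end of each flask.

| flask | starting material | coupling partner | free catalyst | second catalyst | time |
|---|---|---|---|---|---|
| Friday's | 5.0 × 10⁻⁴ M | 0.500 mM | 2.1 µM | 2.5 µM | 2.5 s |
| Sunday's | 5.0 × 10⁻⁴ M | 0.750 mM | 2.1 µM | 2.5 µM | 2.5 s |
| Saturday's | 5.0 × 10⁻⁴ M | 1.10 mM | 2.1 µM | 2.5 µM | 2.5 s |

    starting material + free catalyst ⇌ free catalyst + open intermediate (K1 = 2.9, k1 = 2.31 × 10⁵ M⁻¹ s⁻¹)
    second catalyst + open intermediate ⇌ catalyst intermediate (K2 = 2600 M⁻¹, k2 = 1.62 × 10⁵ M⁻¹ s⁻¹)
    coupling partner + catalyst intermediate ⇌ second catalyst + target (K3 = 14.2, k3 = 1.16 × 10⁵ M⁻¹ s⁻¹)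
    crystals ⇌ target, rate k4*(cs4 - [target]) while solid is left; crystals form when [target] > cs4 (cs4 = 0.25 mM, k4 = 1.49 s⁻¹)
    starting material + coupling partner → uncatalysed product (k5 = 543 M⁻¹ s⁻¹)

- amounts and yields of target count crystals too
- given per volume of solution although it is solid: crystals
- run time (Friday's): 2.5 s

* which of these there is most of at the end, counted by the starting material in it, Friday's (uncatalysed product / open intermediate / target / starting material)
* which of these there is most of at the end, counted by the starting material in it, Sunday's (uncatalysed product / open intermediate / target / starting material)
* which of these there is most of at the end, counted by the starting material in it, Saturday's (uncatalysed product / open intermediate / target / starting material)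
* how much there is at the end of the one of these that leads, in percent of the starting material charged: Friday's
* how much there is at the end of the one of these that leads, in percent of the starting material charged: Sunday's
* how much there is at the end of the one of these that leads, in percent of the starting material charged: Saturday's

Free catalyst comes back unchanged from the opening step, so if I hold coupling partner at its charge, as an estimate, both ways out of starting material are pseudo-first-order and starting material cancels from their ratio. I call this the branch ratio ρ, a selectivity factor: the rate constant of the uncatalysed step times coupling partner, over the rate constant of the opening step times free catalyst. It is 1.23 for Saturday's, 0.840 for Sunday's and 0.560 for Friday's.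

Setting aside the return of open intermediate, and since catalyst intermediate cannot hold more than 2.5 µM, far less than the charge of starting material, I take ρ as an estimate of uncatalysed product over open intermediate plus target. Saturday's ρ, above one, therefore puts uncatalysed product ahead of the open branch in this estimate. In Friday's and Sunday's, open intermediate stands ahead of uncatalysed product if target takes less of the open branch than the gap between ρ and one, which is 0.440 for Friday's and 0.160 for Sunday's.

I reckon target's share as entry at 0.405 s⁻¹ with second catalyst free, times the fraction of catalyst intermediate going forward, over a mean age of 1.25 s. That gives 0.244 for Friday's and 0.295 for Sunday's. Letting starting material fall at both rates together, I commit to open intermediate at 41.2% for Friday's, and uncatalysed product at 40.7% for Sunday's and 51.5% for Saturday's.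

The forecast, from “Hand midpoint stepping at 0.5 s gave these end values”, names open intermediate at 38.2% for Friday's, uncatalysed product at 37.5% for Sunday's and uncatalysed product at 48.8% for Saturday's, the same leaders as mine at lower figures .

The simulation gives open intermediate at 38.8% for Friday's, uncatalysed product at 38.2% for Sunday's and uncatalysed product at 49.8% for Saturday's.

Saturday's uncatalysed product over open intermediate plus target reads 1.33, against a ρ of 1.23. Now take Saturday's recipe with 6.2 × 10⁻⁶ M of second catalyst: second catalyst does not enter ρ, so the reckoning stays at 1.23 and expects material to shift within the open branch, not across it. That neighbour flask ends with uncatalysed product at 48.7%, beside Saturday's 49.8%, with target at 23.2% and open intermediate at 16.1%, a ratio of 1.24.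

The rate constants stand for no real mixture; the run is a simulation.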